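**Plan**

1. Locants used below (daucane frame): ring A = cyclopentane C1(quaternary, CH3)–C2–C3–C4(isopropyl, aroyloxy)–C5(H); ring B = cycloheptenone C1–C5–C6(OH)–C7=C8(CH3)–C9(=O)–C10.
2. Retrosynthetic cuts, in order: the two O–Si bonds and the C9 oxidation level; C8–C9 of ring B; C4–isopropyl together with the C4–O acyl bond; C5–C6 (aldol); C1–CH3 (conjugate addition); the C1–C10 arm.
3. Enabling feature: ring B holds O–C6–C7=C8–C9=O, a 1,4-dioxygenated cis-ene, so C8 and C9 are both acceptor carbons. C8 is carried as the iodine-bearing β-carbon of (Z)-3-iodobut-2-enal and C9 as an aldehyde, and chromium-mediated polarity reversal at C8 joins them.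
4. Forward order: ring A comes from 3-ethoxycyclopent-2-enone; the C10 arm, the C1 methyl, the C5 arm (C6–C8 with its Z-iodide) and the C4 isopropyl/ester are attached in turn; ring B is closed last, at C8–C9, remote from the ring fusion.
5. Stereochemistry: C1 by ligand-controlled copper-catalysed conjugate addition of Me3Al; C5 and C6 relayed from C1 in one anti-selective boron aldol; C4 by addition anti to the C5 arm; the Z-iodoalkene becomes the ring cis-alkene, and the trans ring fusion is fixed before ring closure.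

Key step: step 11

Remark on the chemistry: the target is a 1,3-hydroxy ester (tertiary C4 benzoate, free C6 hydroxyl) that should be prone to base-induced acyl shift to C6, so the ester is installed before the C6 oxygen is freed and no basic step follows. TBS = tert-butyldimethylsilyl, TMS = trimethylsilyl.

**Route**

Step 1
Reactants: 1 but-2-yn-1-ol
Product: 3 (Z)-3-iodobut-2-en-1-ol, via cyclic alkenylaluminate 2 (not isolated)
Conditions: NaAlH2(OCH2CH2OMe)2, THF, 0 °C → rt; then N-iodosuccinimide, −78 °C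
Reagents that add atoms: N-iodosuccinimide, O=C1CCC(=O)N1I
Why: Hydroxyl-directed trans-hydroalumination of the propargylic alcohol places aluminium on C3 inside a five-membered alkoxyaluminate, so iodinolysis with retention should give the Z-alkenyl iodide with iodine cis to the CH2OH carbon.

Step 2
Reactants: 3 (Z)-3-iodobut-2-en-1-ol
Product: 4 (Z)-3-iodobut-2-enal
Conditions: activated MnO2, CH2Cl2, rt; filtered and used at once as a solution
Reagents that add atoms: none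
Why: Allylic alcohol oxidation with MnO2 is neutral and should leave the Z-iodoalkene geometry intact.

Step 3
Reactants: 5 4-hydroxybenzoic acid
Product: 6 TBS 4-(TBS-oxy)benzoate
Conditions: TBSCl (2.3 equiv), imidazole, DMF, rt
Reagents that add atoms: tert-butyldimethylsilyl chloride, CC(C)(C)[Si](C)(C)Cl
Why: Silylation with silyl chloride and imidazole masks the phenol and converts the acid into a silyl ester, which sets up step 4.

Step 4
Reactants: 6 TBS 4-(TBS-oxy)benzoate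
Product: 7 4-(TBS-oxy)benzoyl chloride
Conditions: (COCl)2, DMF (cat.), CH2Cl2, 0 °C → rt
Reagents that add atoms: oxalyl chloride, ClC(=O)C(Cl)=O
Why: A silyl ester is converted directly into the acid chloride by oxalyl chloride under DMF catalysis (Vilsmeier-type activation), under neutral conditions that keep the aryl silyl ether.

Step 5
Reactants: 8 3-ethoxycyclopent-2-en-1-one
Product: 10 3-(1,3-dioxolan-2-ylmethyl)cyclopent-2-en-1-one, via bromomagnesium alkoxide 9 (not isolated)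
Conditions: (1,3-dioxolan-2-ylmethyl)magnesium bromide, THF, 0 °C → rt; then 1 M HCl, 0 °C, short contact
Reagents that add atoms: (1,3-dioxolan-2-ylmethyl)magnesium bromide, Br[Mg]CC1OCCO1; water, O
Why: Stork–Danheiser sequence: 1,2-addition of the Grignard reagent to the vinylogous ester followed by acid-induced 1,3-carbonyl transposition should give the 3-substituted enone, brief cold acid sparing the dioxolane.

Step 6
Reactants: 10 3-(1,3-dioxolan-2-ylmethyl)cyclopent-2-en-1-one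
Product: 12 {[(3R)-3-(1,3-dioxolan-2-ylmethyl)-3-methylcyclopent-1-en-1-yl]oxy}trimethylsilane, via dimethylaluminium enolate 11 (not isolated)
Conditions: Me3Al, copper thiophene-2-carboxylate Cu(O2CC4H3S) (5 mol %), chiral phosphoramidite ligand (biphenol/bis(1-arylethyl)amine type, antipode giving R at C1; 10 mol %), Et2O, −30 °C; then TMSOTf, Et3N, −30 → 0 °C
Reagents that add atoms: trimethylaluminium, C[Al](C)C; trimethylsilyl trifluoromethanesulfonate, C[Si](C)(C)OS(=O)(=O)C(F)(F)F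
Why: Copper-catalysed asymmetric conjugate addition of Me3Al to a β-substituted cyclopentenone builds the quaternary C1 under ligand control, and O-silylation of the aluminium enolate stores the C4–C5 enolate regiochemistry.

Step 7
Reactants: 12 {[(3R)-3-(1,3-dioxolan-2-ylmethyl)-3-methylcyclopent-1-en-1-yl]oxy}trimethylsilane; 4 (Z)-3-iodobut-2-enal
Product: 15 (2S,3R)-3-(1,3-dioxolan-2-ylmethyl)-2-[(1R,2Z)-1-hydroxy-3-iodobut-2-en-1-yl]-3-methylcyclopentan-1-one, via lithium enolate 13 (not isolated), via dicyclohexylboron enolate 14 (not isolated)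
Conditions: MeLi (1.0 equiv), THF, 0 °C; (c-C6H11)2BCl, −78 °C; then 4, −78 → −20 °C; pH 7 buffer–MeOH work-up
Reagents that add atoms: none
Why: Anti-selective boron aldol addition: the ring-locked E-enol borinate reacts through a Zimmerman–Traxler chair, which relates C5 and C6 as anti, and the aldehyde should enter C5 on the face of the C1 methyl, away from the bulkier dioxolanylmethyl arm, so both centres are relayed from C1.

Step 8
Reactants: 15 (2S,3R)-3-(1,3-dioxolan-2-ylmethyl)-2-[(1R,2Z)-1-hydroxy-3-iodobut-2-en-1-yl]-3-methylcyclopentan-1-one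
Product: 16 (2S,3R)-3-(1,3-dioxolan-2-ylmethyl)-2-[(1R,2Z)-3-iodo-1-(TBS-oxy)but-2-en-1-yl]-3-methylcyclopentan-1-one
Conditions: TBSOTf (1.2 equiv), 2,6-lutidine, CH2Cl2, −78 °C
Reagents that add atoms: tert-butyldimethylsilyl trifluoromethanesulfonate, CC(C)(C)[Si](C)(C)OS(=O)(=O)C(F)(F)F
Why: Silyl triflate silylation at low temperature protects the β-hydroxy ketone before retro-aldol or dehydration can intervene and should be faster than attack on the dioxolane.

Step 9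
Reactants: 16 (2S,3R)-3-(1,3-dioxolan-2-ylmethyl)-2-[(1R,2Z)-3-iodo-1-(TBS-oxy)but-2-en-1-yl]-3-methylcyclopentan-1-one; 7 4-(TBS-oxy)benzoyl chloride
Product: 18 (1R,2S,3R)-3-(1,3-dioxolan-2-ylmethyl)-2-[(1R,2Z)-3-iodo-1-(TBS-oxy)but-2-en-1-yl]-3-methyl-1-(propan-2-yl)cyclopentyl 4-(TBS-oxy)benzoate, via chloromagnesium alkoxide 17 (not isolated)
Conditions: i-PrMgCl, CeCl3 (anhydrous), THF, −78 → 0 °C; then 7, DMAP (cat.), 0 → 25 °C
Reagents that add atoms: isopropylmagnesium chloride, CC(C)[Mg]Cl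
Why: CeCl3-modified Grignard 1,2-addition suppresses enolisation, β-hydride reduction and iodine–magnesium exchange, the isopropyl group entering C4 anti to the large C5 side chain so that the C4 oxygen ends cis to C6, and acylation of the alkoxide in the same flask gives the tertiary ester.

Step 10
Reactants: 18 (1R,2S,3R)-3-(1,3-dioxolan-2-ylmethyl)-2-[(1R,2Z)-3-iodo-1-(TBS-oxy)but-2-en-1-yl]-3-methyl-1-(propan-2-yl)cyclopentyl 4-(TBS-oxy)benzoate
Product: 19 (1R,2S,3R)-2-[(1R,2Z)-3-iodo-1-(TBS-oxy)but-2-en-1-yl]-3-methyl-3-(2-oxoethyl)-1-(propan-2-yl)cyclopentyl 4-(TBS-oxy)benzoate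
Conditions: PPTS, acetone–H2O (10:1), 55 °C
Reagents that add atoms: water, O
Why: Mildly acid-catalysed acetal hydrolysis should free the C9 aldehyde without touching the silyl ethers, the tertiary ester or the alkenyl iodide.

Step 11
Reactants: 19 (1R,2S,3R)-2-[(1R,2Z)-3-iodo-1-(TBS-oxy)but-2-en-1-yl]-3-methyl-3-(2-oxoethyl)-1-(propan-2-yl)cyclopentyl 4-(TBS-oxy)benzoate
Product: 20 (1R,3aR,8S,8aS)-5-hydroxy-3a,6-dimethyl-1-(propan-2-yl)-8-(TBS-oxy)-1,2,3,3a,4,5,8,8a-octahydroazulen-1-yl 4-(TBS-oxy)benzoate (both epimers at the new carbinol carbon)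
Conditions: CrCl2 (8 equiv), NiCl2 (2 mol %), DMSO, 25 °C, 0.005 M
Reagents that add atoms: none
Why: Zerovalent nickel, formed from NiCl2 by divalent chromium, inserts into the C8–I bond with retention, transmetallation gives a C8 alkenyl species of trivalent chromium, and this adds to the C9 aldehyde to give the ring B chromium alkoxide. The closest known reaction type is the intramolecular Nozaki–Hiyama–Kishi coupling used for medium-ring allylic alcohols. Ring B closes in the 7-exo-trig mode at a bond remote from the ring fusion, so the trans relation of the C10 arm on C1 and the C6 arm on C5 is carried unchanged into a trans-fused bicycle. The only new stereocentre, C9, is not controlled and need not be, since step 12 oxidises it. The step needs chemoselectivity for C–I and CHO beside the aryl ester, the silyl ethers and the allylic C6 oxygen, which the mild non-basic chromium reagent should secure, and it needs the two chain ends cis on C7=C8, which the Z-iodide carries. High dilution should suppress intermolecular coupling.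

Step 12
Reactants: 20 (1R,3aR,8S,8aS)-5-hydroxy-3a,6-dimethyl-1-(propan-2-yl)-8-(TBS-oxy)-1,2,3,3a,4,5,8,8a-octahydroazulen-1-yl 4-(TBS-oxy)benzoate
Product: 21 (1R,3aR,8S,8aS)-3a,6-dimethyl-5-oxo-1-(propan-2-yl)-8-(TBS-oxy)-1,2,3,3a,4,5,8,8a-octahydroazulen-1-yl 4-(TBS-oxy)benzoate
Conditions: Dess–Martin periodinane, CH2Cl2, 0 °C → rt
Reagents that add atoms: none
Why: Dess–Martin oxidation of the secondary allylic alcohol should converge both C9 epimers to the enone under non-basic conditions.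

Step 13
Reactants: 21 (1R,3aR,8S,8aS)-3a,6-dimethyl-5-oxo-1-(propan-2-yl)-8-(TBS-oxy)-1,2,3,3a,4,5,8,8a-octahydroazulen-1-yl 4-(TBS-oxy)benzoate
Product: 22 (1R,3aR,8S,8aS)-8-hydroxy-3a,6-dimethyl-5-oxo-1-(propan-2-yl)-1,2,3,3a,4,5,8,8a-octahydroazulen-1-yl 4-hydroxybenzoate
Conditions: HF·pyridine, pyridine–THF, 0 °C → rt
Reagents that add atoms: none
Why: Fluoride cleavage of both silyl ethers with buffered HF·pyridine is acidic, not basic, which should prevent acyl shift from the C4 oxygen to the newly freed C6 hydroxyl.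

**Compound list**

1 | but-2-yn-1-ol | CC#CCO | starting material
2 | sodium 2,2-bis(2-methoxyethoxy)-3-methyl-2,5-dihydro-1,2-oxaluminol-2-uide (cyclic Z-alkenylaluminate) | C/C1=C/CO[Al-]1(OCCOC)OCCOC.[Na+] | intermediate
3 | (Z)-3-iodobut-2-en-1-ol | C/C(I)=C/CO | intermediate
4 | (Z)-3-iodobut-2-enal | C/C(I)=C/C=O | intermediate
5 | 4-hydroxybenzoic acid | OC(=O)c1ccc(O)cc1 | starting material
6 | tert-butyldimethylsilyl 4-[(tert-butyldimethylsilyl)oxy]benzoate | CC(C)(C)[Si](C)(C)OC(=O)c1ccc(O[Si](C)(C)C(C)(C)C)cc1 | intermediate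
7 | 4-[(tert-butyldimethylsilyl)oxy]benzoyl chloride | CC(C)(C)[Si](C)(C)Oc1ccc(cc1)C(Cl)=O | intermediate
8 | 3-ethoxycyclopent-2-en-1-one | CCOC1=CC(=O)CC1 | starting material
9 | bromomagnesium 1-(1,3-dioxolan-2-ylmethyl)-3-ethoxycyclopent-2-en-1-olate (racemic) | CCOC1=CC(CC2OCCO2)(O[Mg]Br)CC1 | intermediate
10 | 3-(1,3-dioxolan-2-ylmethyl)cyclopent-2-en-1-one | O=C1C=C(CC2OCCO2)CC1 | intermediate
11 | dimethylaluminium (3R)-3-(1,3-dioxolan-2-ylmethyl)-3-methylcyclopent-1-en-1-olate | C[Al](C)OC1=C[C@](C)(CC1)CC1OCCO1 | intermediate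
12 | {[(3R)-3-(1,3-dioxolan-2-ylmethyl)-3-methylcyclopent-1-en-1-yl]oxy}trimethylsilane | C[Si](C)(C)OC1=C[C@](C)(CC1)CC1OCCO1 | intermediate
13 | lithium (3R)-3-(1,3-dioxolan-2-ylmethyl)-3-methylcyclopent-1-en-1-olate | [Li]OC1=C[C@](C)(CC1)CC1OCCO1 | intermediate
14 | dicyclohexyl{[(3R)-3-(1,3-dioxolan-2-ylmethyl)-3-methylcyclopent-1-en-1-yl]oxy}borane | C1CCCCC1B(OC1=C[C@](C)(CC1)CC1OCCO1)C1CCCCC1 | intermediate
15 | (2S,3R)-3-(1,3-dioxolan-2-ylmethyl)-2-[(1R,2Z)-1-hydroxy-3-iodobut-2-en-1-yl]-3-methylcyclopentan-1-one | C/C(I)=C/[C@H](O)[C@@H]1[C@](C)(CCC1=O)CC1OCCO1 | intermediate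
16 | (2S,3R)-2-[(1R,2Z)-1-{[tert-butyl(dimethyl)silyl]oxy}-3-iodobut-2-en-1-yl]-3-(1,3-dioxolan-2-ylmethyl)-3-methylcyclopentan-1-one | C/C(I)=C/[C@H](O[Si](C)(C)C(C)(C)C)[C@@H]1[C@](C)(CCC1=O)CC1OCCO1 | intermediate
17 | chloromagnesium (1R,2S,3R)-2-[(1R,2Z)-1-{[tert-butyl(dimethyl)silyl]oxy}-3-iodobut-2-en-1-yl]-3-(1,3-dioxolan-2-ylmethyl)-3-methyl-1-(propan-2-yl)cyclopentan-1-olate | C/C(I)=C/[C@H](O[Si](C)(C)C(C)(C)C)[C@@H]1[C@](C)(CC[C@@]1(O[Mg]Cl)C(C)C)CC1OCCO1 | intermediate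
18 | (1R,2S,3R)-2-[(1R,2Z)-1-{[tert-butyl(dimethyl)silyl]oxy}-3-iodobut-2-en-1-yl]-3-(1,3-dioxolan-2-ylmethyl)-3-methyl-1-(propan-2-yl)cyclopentyl 4-{[tert-butyl(dimethyl)silyl]oxy}benzoate | C/C(I)=C/[C@H](O[Si](C)(C)C(C)(C)C)[C@@H]1[C@](C)(CC[C@@]1(OC(=O)c1ccc(O[Si](C)(C)C(C)(C)C)cc1)C(C)C)CC1OCCO1 | intermediate
19 | (1R,2S,3R)-2-[(1R,2Z)-1-{[tert-butyl(dimethyl)silyl]oxy}-3-iodobut-2-en-1-yl]-3-methyl-3-(2-oxoethyl)-1-(propan-2-yl)cyclopentyl 4-{[tert-butyl(dimethyl)silyl]oxy}benzoate | C/C(I)=C/[C@H](O[Si](C)(C)C(C)(C)C)[C@@H]1[C@](C)(CC[C@@]1(OC(=O)c1ccc(O[Si](C)(C)C(C)(C)C)cc1)C(C)C)CC=O | intermediate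
20 | (1R,3aR,8S,8aS)-8-{[tert-butyl(dimethyl)silyl]oxy}-5-hydroxy-3a,6-dimethyl-1-(propan-2-yl)-1,2,3,3a,4,5,8,8a-octahydroazulen-1-yl 4-{[tert-butyl(dimethyl)silyl]oxy}benzoate (carbinol epimers at ring position 5) | CC1=C[C@H](O[Si](C)(C)C(C)(C)C)[C@@H]2[C@](C)(CC[C@@]2(OC(=O)c2ccc(O[Si](C)(C)C(C)(C)C)cc2)C(C)C)CC1O | intermediate
21 | (1R,3aR,8S,8aS)-8-{[tert-butyl(dimethyl)silyl]oxy}-3a,6-dimethyl-5-oxo-1-(propan-2-yl)-1,2,3,3a,4,5,8,8a-octahydroazulen-1-yl 4-{[tert-butyl(dimethyl)silyl]oxy}benzoate | CC1=C[C@H](O[Si](C)(C)C(C)(C)C)[C@@H]2[C@](C)(CC[C@@]2(OC(=O)c2ccc(O[Si](C)(C)C(C)(C)C)cc2)C(C)C)CC1=O | intermediate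
22 | (1R,3aR,8S,8aS)-8-hydroxy-3a,6-dimethyl-5-oxo-1-(propan-2-yl)-1,2,3,3a,4,5,8,8a-octahydroazulen-1-yl 4-hydroxybenzoate | CC1=C[C@H](O)[C@@H]2[C@](C)(CC[C@@]2(OC(=O)c2ccc(O)cc2)C(C)C)CC1=O | target

**Step count and risks**

Total step count: 13. Longest linear sequence: 9 steps (steps 5 to 13, from 8).

Steps most likely to fail:

1. Step 7. The aldol may discriminate poorly between the two faces of C5 (methyl against dioxolanylmethyl on C1), and the β-iodo enal may suffer addition–elimination or Z-to-E isomerisation under enolate conditions. The fallback sets out from 12 and comes back at 15, and it brings in the iodide only after the carbon–carbon bond is made. The same lithium-to-boron enolate exchange is followed by addition of commercial but-2-ynal, the slimmest possible partner in the closed transition state, which should give (2S,3R)-3-(1,3-dioxolan-2-ylmethyl)-2-[(1R)-1-hydroxybut-2-yn-1-yl]-3-methylcyclopentan-1-one F9, from which a wrong C5 epimer can be removed. Ruthenium-catalysed trans-hydrosilylation of the propargylic alcohol ([Cp*Ru(MeCN)3]PF6, Et3SiH, CH2Cl2) should place silicon on the distal carbon and give (2S,3R)-3-(1,3-dioxolan-2-ylmethyl)-2-[(1R,2Z)-1-hydroxy-3-(triethylsilyl)but-2-en-1-yl]-3-methylcyclopentan-1-one F10. Iododesilylation with retention (N-iodosuccinimide, hexafluoroisopropanol, 0 °C) then returns to 15.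

2. Step 11. Closure of the seven-membered ring may be slow, so that reductive loss of iodine or intermolecular coupling takes over. The fallback sets out from 12 and comes back at 21, and it closes ring B at C7=C8 by olefin metathesis instead. Boron aldol addition of 12 (through 13 and 14) to acrolein should give (2S,3R)-3-(1,3-dioxolan-2-ylmethyl)-2-[(1S)-1-hydroxyprop-2-en-1-yl]-3-methylcyclopentan-1-one F1. Silylation (TBSOTf, 2,6-lutidine) gives (2S,3R)-2-[(1S)-1-(TBS-oxy)prop-2-en-1-yl]-3-(1,3-dioxolan-2-ylmethyl)-3-methylcyclopentan-1-one F2. Addition of i-PrMgCl/CeCl3 and acylation with 7 give (1R,2S,3R)-2-[(1S)-1-(TBS-oxy)prop-2-en-1-yl]-3-(1,3-dioxolan-2-ylmethyl)-3-methyl-1-(propan-2-yl)cyclopentyl 4-(TBS-oxy)benzoate F3. Acetal hydrolysis (PPTS, wet acetone) gives (1R,2S,3R)-2-[(1S)-1-(TBS-oxy)prop-2-en-1-yl]-3-methyl-3-(2-oxoethyl)-1-(propan-2-yl)cyclopentyl 4-(TBS-oxy)benzoate F4. Isopropenylmagnesium bromide at −78 °C gives (1R,2S,3R)-2-[(1S)-1-(TBS-oxy)prop-2-en-1-yl]-3-(2-hydroxy-3-methylbut-3-en-1-yl)-3-methyl-1-(propan-2-yl)cyclopentyl 4-(TBS-oxy)benzoate F5, and Dess–Martin oxidation gives (1R,2S,3R)-2-[(1S)-1-(TBS-oxy)prop-2-en-1-yl]-3-methyl-3-(3-methyl-2-oxobut-3-en-1-yl)-1-(propan-2-yl)cyclopentyl 4-(TBS-oxy)benzoate F6. Ring-closing metathesis with the second-generation Grubbs catalyst (toluene, 80 °C) then returns to 21.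

3. Step 9. The branched Grignard reagent may enolise or reduce the hindered ketone, iodine–magnesium exchange may erode the alkenyl iodide, and acylation of the congested alkoxide may stall or be overtaken by silyl migration from the C6 oxygen. The fallback sets out from 16 and comes back at 18, using an sp2 nucleophile that cannot deliver hydride and a separate acylation. Isopropenylmagnesium bromide/CeCl3 should give (1S,2S,3R)-2-[(1R,2Z)-3-iodo-1-(TBS-oxy)but-2-en-1-yl]-3-(1,3-dioxolan-2-ylmethyl)-3-methyl-1-(prop-1-en-2-yl)cyclopentan-1-ol F7. Deprotonation with KHMDS at −78 °C and acylation with 7 give (1S,2S,3R)-2-[(1R,2Z)-3-iodo-1-(TBS-oxy)but-2-en-1-yl]-3-(1,3-dioxolan-2-ylmethyl)-3-methyl-1-(prop-1-en-2-yl)cyclopentyl 4-(TBS-oxy)benzoate F8. Diimide (2-nitrobenzenesulfonohydrazide, Et3N) should reduce the 1,1-disubstituted alkene in preference to the trisubstituted iodoalkene and return to 18.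

Further compounds
F1 | step 11 | (2S,3R)-3-(1,3-dioxolan-2-ylmethyl)-2-[(1S)-1-hydroxyprop-2-en-1-yl]-3-methylcyclopentan-1-one | C=C[C@H](O)[C@@H]1[C@](C)(CCC1=O)CC1OCCO1
F2 | step 11 | (2S,3R)-2-[(1S)-1-{[tert-butyl(dimethyl)silyl]oxy}prop-2-en-1-yl]-3-(1,3-dioxolan-2-ylmethyl)-3-methylcyclopentan-1-one | C=C[C@H](O[Si](C)(C)C(C)(C)C)[C@@H]1[C@](C)(CCC1=O)CC1OCCO1
F3 | step 11 | (1R,2S,3R)-2-[(1S)-1-{[tert-butyl(dimethyl)silyl]oxy}prop-2-en-1-yl]-3-(1,3-dioxolan-2-ylmethyl)-3-methyl-1-(propan-2-yl)cyclopentyl 4-{[tert-butyl(dimethyl)silyl]oxy}benzoate | C=C[C@H](O[Si](C)(C)C(C)(C)C)[C@@H]1[C@](C)(CC[C@@]1(OC(=O)c1ccc(O[Si](C)(C)C(C)(C)C)cc1)C(C)C)CC1OCCO1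
F4 | step 11 | (1R,2S,3R)-2-[(1S)-1-{[tert-butyl(dimethyl)silyl]oxy}prop-2-en-1-yl]-3-methyl-3-(2-oxoethyl)-1-(propan-2-yl)cyclopentyl 4-{[tert-butyl(dimethyl)silyl]oxy}benzoate | C=C[C@H](O[Si](C)(C)C(C)(C)C)[C@@H]1[C@](C)(CC[C@@]1(OC(=O)c1ccc(O[Si](C)(C)C(C)(C)C)cc1)C(C)C)CC=O
F5 | step 11 | (1R,2S,3R)-2-[(1S)-1-{[tert-butyl(dimethyl)silyl]oxy}prop-2-en-1-yl]-3-(2-hydroxy-3-methylbut-3-en-1-yl)-3-methyl-1-(propan-2-yl)cyclopentyl 4-{[tert-butyl(dimethyl)silyl]oxy}benzoate (carbinol epimers) | C=C[C@H](O[Si](C)(C)C(C)(C)C)[C@@H]1[C@](C)(CC[C@@]1(OC(=O)c1ccc(O[Si](C)(C)C(C)(C)C)cc1)C(C)C)CC(O)C(C)=C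
F6 | step 11 | (1R,2S,3R)-2-[(1S)-1-{[tert-butyl(dimethyl)silyl]oxy}prop-2-en-1-yl]-3-methyl-3-(3-methyl-2-oxobut-3-en-1-yl)-1-(propan-2-yl)cyclopentyl 4-{[tert-butyl(dimethyl)silyl]oxy}benzoate | C=C[C@H](O[Si](C)(C)C(C)(C)C)[C@@H]1[C@](C)(CC[C@@]1(OC(=O)c1ccc(O[Si](C)(C)C(C)(C)C)cc1)C(C)C)CC(=O)C(C)=C
F7 | step 9 | (1S,2S,3R)-2-[(1R,2Z)-1-{[tert-butyl(dimethyl)silyl]oxy}-3-iodobut-2-en-1-yl]-3-(1,3-dioxolan-2-ylmethyl)-3-methyl-1-(prop-1-en-2-yl)cyclopentan-1-ol | C/C(I)=C/[C@H](O[Si](C)(C)C(C)(C)C)[C@@H]1[C@](C)(CC[C@@]1(O)C(C)=C)CC1OCCO1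
F8 | step 9 | (1S,2S,3R)-2-[(1R,2Z)-1-{[tert-butyl(dimethyl)silyl]oxy}-3-iodobut-2-en-1-yl]-3-(1,3-dioxolan-2-ylmethyl)-3-methyl-1-(prop-1-en-2-yl)cyclopentyl 4-{[tert-butyl(dimethyl)silyl]oxy}benzoate | C/C(I)=C/[C@H](O[Si](C)(C)C(C)(C)C)[C@@H]1[C@](C)(CC[C@@]1(OC(=O)c1ccc(O[Si](C)(C)C(C)(C)C)cc1)C(C)=C)CC1OCCO1
F9 | step 7 | (2S,3R)-3-(1,3-dioxolan-2-ylmethyl)-2-[(1R)-1-hydroxybut-2-yn-1-yl]-3-methylcyclopentan-1-one | CC#C[C@H](O)[C@@H]1[C@](C)(CCC1=O)CC1OCCO1
F10 | step 7 | (2S,3R)-3-(1,3-dioxolan-2-ylmethyl)-2-[(1R,2Z)-1-hydroxy-3-(triethylsilyl)but-2-en-1-yl]-3-methylcyclopentan-1-one | C/C([Si](CC)(CC)CC)=C/[C@H](O)[C@@H]1[C@](C)(CCC1=O)CC1OCCO1
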